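**Retrosynthetic overview**
1. Numbering (cembrane style): C1 = ring CH carrying the acrylate carbon C15 (C16 = lactone C=O, C17 = exo-CH2). C2 and C3 = ring CH2, C4 = quaternary C(Me)–O(lactone), C5 = CHOH, C8=C9 = Z-alkene, C12 = C(Me)OH, C13 = CHOH, C14 = CH2.
2. Last ring (seven-membered α-methylene lactone): C16 is inserted as CO between C15 (enol triflate of a C15 methyl ketone) and the free tertiary C4–OH.
3. First ring (14-membered carbocycle), key disconnection C2–C3, the bond common to both rings. Two electrophilic CH2 carbons are joined reductively: the oxirane CH2 (C3) of a C3–C4 epoxide and the exo-methylene (C2) of a temporary α-methylene-γ-butyrolactone C13–O–C15(=O)–C1.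
4. Enabling feature: C3 sits next to the oxygenated quaternary C4, so the oxygen is already in place as an epoxide and there is no β-hydrogen. C2 sits next to C1, which lies 1,3 to the C13 carbinol. C1–C14–C13–O can therefore be tied with C15 into a five-membered lactone that activates C2 and relays the C13 configuration to C1.
5. The acyclic precursor comes from a B-alkyl Suzuki union (C9–C10) of two fragments. Each contains an erythro 2-methyl-1,2-epoxy-3-ol made by Sharpless kinetic resolution, with antipodal tartrates.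

Key step: step 11

Remark: C5 and C13 are made racemic on purpose and resolved during epoxidation, so at most half of 8 and of 14 is carried on. Compounds 1, 2, 7, 11 and 12 are taken as commercial.

Step 1
Reactants: 1 2-(2-bromoethyl)-1,3-dioxolane; 2 propyne
Product: 5 2-[(3Z)-4-iodo-3-methylbut-3-en-1-yl]-1,3-dioxolane, via Grignard reagent 3 (not isolated), via (Z)-vinylcopper 4 (not isolated)
Conditions: Mg, THF, 25 °C; CuBr·SMe2, Et2O/Me2S, −45 °C; 2, −25 °C; I2, −78 → 0 °C
Reagents that add atoms: iodine, II
Why: Normant carbocupration: the alkylcopper adds syn to propyne with the alkyl group going to the internal carbon, and iodinolysis with retention places the chain cis to iodine, which fixes the later Z geometry of C8=C9.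

Step 2
Reactants: 5 2-[(3Z)-4-iodo-3-methylbut-3-en-1-yl]-1,3-dioxolane
Product: 6 (4Z)-5-iodo-4-methylpent-4-enal
Conditions: 2 M HCl, acetone, 25 °C
Reagents that add atoms: water, O
Why: Acid-catalysed acetal hydrolysis, to which the vinyl iodide is inert.

Step 3
Reactants: 6 (4Z)-5-iodo-4-methylpent-4-enal; 7 isopropenylmagnesium bromide
Product: 8 rac-(6Z)-7-iodo-2,6-dimethylhepta-1,6-dien-3-ol
Conditions: THF, −78 → −20 °C; H2O
Reagents that add atoms: none
Why: Grignard 1,2-addition to the aldehyde at low temperature, where iodine–magnesium exchange at the vinyl iodide should not compete; C5 is formed racemic.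

Step 4
Reactants: 8 rac-(6Z)-7-iodo-2,6-dimethylhepta-1,6-dien-3-ol
Product: 9 (1S,4Z)-5-iodo-4-methyl-1-[(2R)-2-methyloxiran-2-yl]pent-4-en-1-ol
Conditions: Ti(OiPr)4 (10 mol %), L-(+)-DIPT (12 mol %), t-BuOOH (0.45 equiv), 4 Å MS, CH2Cl2, −20 °C
Reagents that add atoms: tert-butyl hydroperoxide, CC(C)(C)OO
Why: Sharpless kinetic resolution by asymmetric epoxidation: with L-(+)-DIPT the (S)-alcohol should be epoxidised much faster and erythro-selectively, so C5 (S) is set by selection and C4 (R) by the reagent reinforced by A1,2 strain, while the slow (R)-enantiomer of 8 is separated.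

Step 5
Reactants: 9 (1S,4Z)-5-iodo-4-methyl-1-[(2R)-2-methyloxiran-2-yl]pent-4-en-1-ol
Product: 10 tert-butyldimethylsilyl ether of 9 (C5–OTBS)
Conditions: TBSCl, imidazole, DMAP (cat.), DMF, 35 °C
Reagents that add atoms: tert-butyldimethylsilyl chloride, CC(C)(C)[Si](C)(C)Cl
Why: Base-mediated silylation of the only hydroxyl group, chosen over silyl triflate conditions so that the acid-sensitive 2,2-disubstituted epoxide is not touched.

Step 6
Reactants: 11 methacrolein; 12 2,3-dibromopropene
Product: 14 rac-5-bromo-2-methylhexa-1,5-dien-3-ol, via 2-bromoallylindium dibromide 13 (not isolated)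
Conditions: In, THF/H2O (1:1), 25 °C
Reagents that add atoms: none
Why: Barbier-type indium-mediated 2-bromoallylation, which adds 1,2 to the enal and keeps the vinyl bromide; C13 is formed racemic.

Step 7
Reactants: 14 rac-5-bromo-2-methylhexa-1,5-dien-3-ol
Product: 15 (1R)-3-bromo-1-[(2S)-2-methyloxiran-2-yl]but-3-en-1-ol
Conditions: Ti(OiPr)4 (10 mol %), D-(−)-DIPT (12 mol %), t-BuOOH (0.45 equiv), 4 Å MS, CH2Cl2, −20 °C
Reagents that add atoms: tert-butyl hydroperoxide, CC(C)(C)OO
Why: Sharpless kinetic resolution with the antipodal tartrate: the (R)-alcohol should react fast and erythro-selectively at the electron-rich isopropenyl group only, which sets C13 (R) by selection and C12 (S) by the reagent.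

Step 8
Reactants: 15 (1R)-3-bromo-1-[(2S)-2-methyloxiran-2-yl]but-3-en-1-ol
Product: 16 (3S,4R)-6-bromo-3-methylhepta-1,6-diene-3,4-diol
Conditions: Me3S+ I− (4 equiv), n-BuLi (3.8 equiv), THF, −10 → 25 °C
Reagents that add atoms: trimethylsulfonium iodide, C[S+](C)C.[I-]
Why: One-carbon homologation of an epoxide to an allylic alcohol with excess dimethylsulfonium methylide (attack at the oxirane CH2, then ylide-induced loss of Me2S); the C12–O bond is not broken, so C12 keeps its configuration.

Step 9
Reactants: 16 (3S,4R)-6-bromo-3-methylhepta-1,6-diene-3,4-diol; 10 tert-butyldimethylsilyl ether of 9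
Product: 18 (4R,5S,8Z,12S)-2-bromo-12-[(tert-butyldimethylsilyl)oxy]-5,9-dimethyl-12-[(2R)-2-methyloxiran-2-yl]dodeca-1,8-diene-4,5-diol, via B-alkyl-9-BBN 17 (not isolated)
Conditions: 16, 9-BBN (3.3 equiv), THF, 25 °C; aq. Cs2CO3; then 10, Pd(dppf)Cl2 (5 mol %), AsPh3, DMF, 25 °C
Reagents that add atoms: none
Why: 9-BBN should hydroborate the monosubstituted vinyl group terminally in preference to the electron-poor 2-bromoalkene, and the B-alkyl Suzuki–Miyaura coupling takes place at the more reactive C–I bond with retention, so the Z alkene is carried over.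

Step 10
Reactants: 18 (4R,5S,8Z,12S)-2-bromo-12-[(tert-butyldimethylsilyl)oxy]-5,9-dimethyl-12-[(2R)-2-methyloxiran-2-yl]dodeca-1,8-diene-4,5-diol
Product: 19 (5R)-5-{(2S,5Z,9S)-9-[(tert-butyldimethylsilyl)oxy]-2-hydroxy-6-methyl-9-[(2R)-2-methyloxiran-2-yl]non-5-en-2-yl}-3-methylenedihydrofuran-2(3H)-one
Conditions: Pd(PPh3)4 (5 mol %), CO (1 atm), K2CO3, DMF, 60 °C
Reagents that add atoms: carbon monoxide, [C-]#[O+]
Why: Palladium-catalysed carbonylative lactonisation of a 3-bromobut-3-en-1-ol: the acylpalladium is captured by C13–OH in a five-membered closure that outruns the six-membered one through the tertiary C12–OH, and the non-allylic epoxide is not a substrate for Pd(0).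

Step 11
Reactants: 19 (5R)-5-{(2S,5Z,9S)-9-[(tert-butyldimethylsilyl)oxy]-2-hydroxy-6-methyl-9-[(2R)-2-methyloxiran-2-yl]non-5-en-2-yl}-3-methylenedihydrofuran-2(3H)-one
Product: 21 (1R,4R,5S,8Z,12S,13R)-5-[(tert-butyldimethylsilyl)oxy]-4,12-dihydroxy-4,8,12-trimethylcyclotetradec-8-ene-1,13-carbolactone (C15 carbonyl on C1 esterified by O–C13), via β-hydroxyalkylcobalamin 20 (not isolated)
Conditions: vitamin B12 (10 mol %), Zn, NH4Cl, DMF, blue LEDs, 25 °C, 19 added over 12 h (final 1 mM)
Reagents that add atoms: none
Why: Proposed new method: Zn-generated cob(I)alamin attacks the unhindered oxirane CH2 (C3) in an SN2 step, visible light homolyses the β-hydroxyalkyl–Co(III) bond of 20 (which cannot lose Co–H because C4 bears no hydrogen), and the nucleophilic primary C3 radical adds to the exo-methylene carbon C2, so two electrophilic CH2 carbons are joined by polarity reversal. The closest known reaction types are cobalt(I)-mediated epoxide–olefin radical cyclisations to five- and six-membered rings, vitamin-B12-catalysed Giese additions and tin-hydride Giese macrocyclisations of ω-iodoalkyl enones; merging them in a catalytic 14-membered closure is the new element. The one ring closed is the 14-membered carbocycle, in the 14-endo-trig mode, which turns the monocyclic lactone into the bridged bicycle and frees the tertiary C4–OH with its configuration intact because the C4–O bond is never broken. The only new stereocentre, C1, arises when the tertiary α-lactone radical is reduced to the zinc enolate and protonated (or takes up H) from the lactone face opposite the C12 substituent on C13, the face not covered by the new bridge, which should give the cis-α,γ-disubstituted lactone, also the thermodynamically preferred epimer. The step needs regioselective epoxide opening (secured by the 2,2-disubstitution), attack on C2 rather than on the electron-rich C8=C9 alkene (secured by polarity matching and the s-cis exo-methylene lactone, further activated by Zn(II)), and ring closure ahead of intermolecular addition or reduction (secured by slow addition at high dilution and the absence of a fast hydrogen-atom donor).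

Step 12
Reactants: 21 (1R,4R,5S,8Z,12S,13R)-5-[(tert-butyldimethylsilyl)oxy]-4,12-dihydroxy-4,8,12-trimethylcyclotetradec-8-ene-1,13-carbolactone
Product: 22 methyl (1R,4R,5S,8Z,12S,13R)-5-[(tert-butyldimethylsilyl)oxy]-4-hydroxy-12,13-(isopropylidenedioxy)-4,8,12-trimethylcyclotetradec-8-ene-1-carboxylate
Conditions: Me2C(OMe)2, MeOH, TsOH·H2O (5 mol %), 25 °C
Reagents that add atoms: 2,2-dimethoxypropane, COC(C)(C)OC; methanol, CO
Why: Acid-catalysed lactone methanolysis pulled forward by transacetalisation, because the freed C13–OH is trapped with the neighbouring C12–OH as an acetonide; doing this at the ester level avoids a keto-diol that could collapse to an internal ketal, and no stereocentre is touched.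

Step 13
Reactants: 22 methyl (1R,4R,5S,8Z,12S,13R)-5-[(tert-butyldimethylsilyl)oxy]-4-hydroxy-12,13-(isopropylidenedioxy)-4,8,12-trimethylcyclotetradec-8-ene-1-carboxylate
Product: 24 1-{(1R,4R,5S,8Z,12S,13R)-5-[(tert-butyldimethylsilyl)oxy]-4-hydroxy-12,13-(isopropylidenedioxy)-4,8,12-trimethylcyclotetradec-8-en-1-yl}ethanone, via Weinreb amide 23 (not isolated)
Conditions: MeNH(OMe)·HCl, i-PrMgCl, THF, −20 °C; then MeMgBr, 0 °C
Reagents that add atoms: methylmagnesium bromide, C[Mg]Br; N,O-dimethylhydroxylamine hydrochloride, CNOC.Cl (atoms only in 23)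
Why: One-pot Weinreb ketone synthesis: the magnesium amide converts the ester into the N-methoxy-N-methylamide, whose chelated adduct with MeMgBr stops at the ketone stage, and C1 should not epimerise at these temperatures.

Step 14
Reactants: 24 1-{(1R,4R,5S,8Z,12S,13R)-5-[(tert-butyldimethylsilyl)oxy]-4-hydroxy-12,13-(isopropylidenedioxy)-4,8,12-trimethylcyclotetradec-8-en-1-yl}ethanone
Product: 25 1-{(1R,4R,5S,8Z,12S,13R)-5-[(tert-butyldimethylsilyl)oxy]-4-hydroxy-12,13-(isopropylidenedioxy)-4,8,12-trimethylcyclotetradec-8-en-1-yl}ethenyl trifluoromethanesulfonate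
Conditions: KHMDS (2.2 equiv), THF, −78 °C; PhNTf2
Reagents that add atoms: N-phenylbis(trifluoromethanesulfonimide), O=S(=O)(C(F)(F)F)N(c1ccccc1)S(=O)(=O)C(F)(F)F
Why: Kinetic enolate formation at the methyl group (less hindered than the C1 methine, so C1 is preserved) followed by O-triflation; the hindered tertiary C4 alkoxide should not be sulfonylated by the mild triflimide.

Step 15
Reactants: 25 1-{(1R,4R,5S,8Z,12S,13R)-5-[(tert-butyldimethylsilyl)oxy]-4-hydroxy-12,13-(isopropylidenedioxy)-4,8,12-trimethylcyclotetradec-8-en-1-yl}ethenyl trifluoromethanesulfonate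
Product: 26 5-O-(tert-butyldimethylsilyl)-12,13-O-isopropylidene derivative of 27
Conditions: Pd(OAc)2 (10 mol %), dppf, CO (1 atm), i-Pr2NEt, DMAP, DMF, 60 °C
Reagents that add atoms: carbon monoxide, [C-]#[O+]
Why: Palladium-catalysed carbonylative lactonisation of a hydroxy enol triflate: CO insertion gives the acylpalladium at C16, which (relayed by DMAP) is captured transannularly by C4–OH, the only free hydroxyl group, and this closes the seven-membered α-methylene lactone directly.

Step 16
Reactants: 26 5-O-(tert-butyldimethylsilyl)-12,13-O-isopropylidene derivative of 27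
Product: 27 (1R,4R,5S,8Z,12S,13R)-5,12,13-trihydroxycembra-8,15(17)-dien-16,4-olide (CNP0263298.1)
Conditions: 48% aq. HF, MeCN, 0 → 25 °C
Reagents that add atoms: none
Why: Global deprotection under mildly acidic fluoride conditions removes the silyl ether and hydrolyses the acetonide without base, so acyl migration to C5–O or C13–O and Michael addition to the acrylate should be avoided.

**Compound list**
1 | 2-(2-bromoethyl)-1,3-dioxolane | BrCCC1OCCO1 | starting material
2 | propyne | CC#C | starting material
3 | [2-(1,3-dioxolan-2-yl)ethyl]magnesium bromide | Br[Mg]CCC1OCCO1 | intermediate (not isolated)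
4 | (Z)-[4-(1,3-dioxolan-2-yl)-2-methylbut-1-en-1-yl]copper | [Cu]/C=C(/C)CCC1OCCO1 | intermediate (not isolated)
5 | 2-[(3Z)-4-iodo-3-methylbut-3-en-1-yl]-1,3-dioxolane | I/C=C(/C)CCC1OCCO1 | intermediate
6 | (4Z)-5-iodo-4-methylpent-4-enal | O=CCC/C(C)=C\I | intermediate
7 | isopropenylmagnesium bromide | C=C(C)[Mg]Br | starting material
8 | rac-(6Z)-7-iodo-2,6-dimethylhepta-1,6-dien-3-ol | C=C(C)C(O)CC/C(C)=C\I | intermediate
9 | (1S,4Z)-5-iodo-4-methyl-1-[(2R)-2-methyloxiran-2-yl]pent-4-en-1-ol | C[C@@]1(CO1)[C@@H](O)CC/C(C)=C\I | intermediate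
10 | TBS ether of 9 | C[C@@]1(CO1)[C@@H](O[Si](C)(C)C(C)(C)C)CC/C(C)=C\I | intermediate
11 | methacrolein | C=C(C)C=O | starting material
12 | 2,3-dibromopropene | C=C(Br)CBr | starting material
13 | 2-bromoallylindium dibromide | C=C(Br)C[In](Br)Br | intermediate (not isolated)
14 | rac-5-bromo-2-methylhexa-1,5-dien-3-ol | C=C(C)C(O)CC(Br)=C | intermediate
15 | (1R)-3-bromo-1-[(2S)-2-methyloxiran-2-yl]but-3-en-1-ol | C[C@]1(CO1)[C@H](O)CC(Br)=C | intermediate
16 | (3S,4R)-6-bromo-3-methylhepta-1,6-diene-3,4-diol | C=C[C@](C)(O)[C@H](O)CC(Br)=C | intermediate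
17 | B-[(3S,4R)-6-bromo-3,4-dihydroxy-3-methylhept-6-en-1-yl]-9-BBN | B1(C2CCCC1CCC2)CC[C@](C)(O)[C@H](O)CC(Br)=C | intermediate (not isolated)
18 | (4R,5S,8Z,12S)-2-bromo-12-(TBSO)-5,9-dimethyl-12-[(2R)-2-methyloxiran-2-yl]dodeca-1,8-diene-4,5-diol | C[C@@]1(CO1)[C@@H](O[Si](C)(C)C(C)(C)C)CC/C(C)=C\CC[C@](C)(O)[C@H](O)CC(Br)=C | intermediate
19 | epoxy α-methylene-γ-butyrolactone (acyclic key-step precursor; 4R,5S,8Z,12S,13R) | C[C@@]1(CO1)[C@@H](O[Si](C)(C)C(C)(C)C)CC/C(C)=C\CC[C@](C)(O)[C@H]2CC(=C)C(=O)O2 | intermediate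
20 | β-hydroxyalkylcobalamin from 19 (Co on C3; corrin and axial ligands omitted; stereocentres as in 19) | [Co]C[C@@](C)(O)[C@@H](O[Si](C)(C)C(C)(C)C)CC/C(C)=C\CC[C@](C)(O)[C@H]1CC(=C)C(=O)O1 | intermediate (not isolated)
21 | bridged macrocyclic γ-lactone (1R,4R,5S,8Z,12S,13R) | O=C1O[C@@H]2C[C@H]1CC[C@@](C)(O)[C@@H](O[Si](C)(C)C(C)(C)C)CC/C(C)=C\CC[C@]2(C)O | intermediate
22 | methyl ester 12,13-acetonide | COC(=O)[C@@H]1CC[C@@](C)(O)[C@@H](O[Si](C)(C)C(C)(C)C)CC/C(C)=C\CC[C@]2(C)OC(C)(C)O[C@@H]2C1 | intermediate
23 | Weinreb amide 12,13-acetonide | CON(C)C(=O)[C@@H]1CC[C@@](C)(O)[C@@H](O[Si](C)(C)C(C)(C)C)CC/C(C)=C\CC[C@]2(C)OC(C)(C)O[C@@H]2C1 | intermediate (not isolated)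
24 | C15 methyl ketone | CC(=O)[C@@H]1CC[C@@](C)(O)[C@@H](O[Si](C)(C)C(C)(C)C)CC/C(C)=C\CC[C@]2(C)OC(C)(C)O[C@@H]2C1 | intermediate
25 | C15 enol triflate | C=C(OS(=O)(=O)C(F)(F)F)[C@@H]1CC[C@@](C)(O)[C@@H](O[Si](C)(C)C(C)(C)C)CC/C(C)=C\CC[C@]2(C)OC(C)(C)O[C@@H]2C1 | intermediate
26 | 5-O-TBS-12,13-O-isopropylidene derivative of 27 | C=C1C(=O)O[C@]2(C)CC[C@@H]1C[C@H]3OC(C)(C)O[C@@]3(C)CC/C=C(/C)CC[C@@H]2O[Si](C)(C)C(C)(C)C | intermediate
27 | CNP0263298.1, (1R,4R,5S,8Z,12S,13R)-5,12,13-trihydroxycembra-8,15(17)-dien-16,4-olide | C=C1C(=O)O[C@]2(C)CC[C@@H]1C[C@@H](O)[C@@](C)(O)CC/C=C(/C)CC[C@@H]2O | target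

Total step count: 16. Longest linear sequence: 13 steps (steps 1–5, then 9–16).

**Steps most likely to fail**

First, step 11.
- What may go wrong: the primary C3 radical may be lost before ring closure. The routes are a 1,5-hydrogen shift from the allylic C7–H, early reduction, or intermolecular addition. Cob(I)alamin may also be consumed by the Michael acceptor instead of the epoxide.
- Fallback (known chemistry): starting from 19, the epoxide is opened at its CH2 terminus with LiI/AcOH in THF to give the C3 iodohydrin F1.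
- This is then cyclised by the classical tin-hydride Giese macrocyclisation (Bu3SnH and AIBN added by syringe pump to refluxing benzene at millimolar concentration). Hydrogen transfer to the convex lactone face gives 21, where the route is rejoined.

Second, step 15.
- What may go wrong: capture of the acylpalladium by the hindered tertiary C4–OH may be too slow, so that hydrolysis or decomposition of the acyl complex takes over.
- Fallback: this separates C–C from C–O bond formation. Starting from 25, palladium-catalysed hydroxycarbonylation (Pd(OAc)2, dppf, CO, KOAc, wet DMSO) gives the 2-substituted acrylic acid F2.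
- The acid is closed onto C4–OH by Shiina lactonisation (2-methyl-6-nitrobenzoic anhydride, DMAP, high dilution) to give 26.

Third, step 12.
- What may go wrong: opening of the bridged lactone may be incomplete, or the C5 silyl ether may be lost under acid. A freed C4/C5 diol would then be blocked as an acetonide.
- Fallback: this opens the lactone under non-acidic conditions. Starting from 21, aminolysis with Me2AlN(OMe)Me (from AlMe3 and MeNH(OMe)·HCl, CH2Cl2, 0 °C) gives the trihydroxy Weinreb amide F3.
- Its 12,13-diol is closed at once with 2-methoxypropene and catalytic PPTS at 0 °C to give 23, which is taken on with MeMgBr as in step 13.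

**Further compounds**
F1 | step 11 | C3 iodohydrin of 19 (I on C3, OH on C4, all stereocentres arranged as in 19) | IC[C@@](C)(O)[C@@H](O[Si](C)(C)C(C)(C)C)CC/C(C)=C\CC[C@](C)(O)[C@H]1CC(=C)C(=O)O1
F2 | step 15 | 2-{(1R,4R,5S,8Z,12S,13R)-5-(TBSO)-4-hydroxy-12,13-(isopropylidenedioxy)-4,8,12-trimethylcyclotetradec-8-en-1-yl}acrylic acid | C=C(C(=O)O)[C@@H]1CC[C@@](C)(O)[C@@H](O[Si](C)(C)C(C)(C)C)CC/C(C)=C\CC[C@]2(C)OC(C)(C)O[C@@H]2C1
F3 | step 12 | (1R,4R,5S,8Z,12S,13R)-5-(TBSO)-4,12,13-trihydroxy-N-methoxy-N,4,8,12-tetramethylcyclotetradec-8-ene-1-carboxamide | CON(C)C(=O)[C@@H]1CC[C@@](C)(O)[C@@H](O[Si](C)(C)C(C)(C)C)CC/C(C)=C\CC[C@](C)(O)[C@H](O)C1
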